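Over 20 h each flask turns a small charge of initiator into chains, and the count to make is how many monomer units end up on each chain.

| setting | Tuesday's | Thursday's | epsilon | zeta |
|---|---|---|---|---|
| free monomer | 26 mM | 35 mM | 19 mM | 30 mM |
| protic impurity | 1.9 mM | 1.9 mM | 1.90 mM | 1.90 mM |
| initiator | 1 mol% | 1 mol% | 1 mol% | 1 mol% |
| remark | run made earlier | run made earlier |  |  |
| time |  |  | 20 h | 20 h |

| run | time / h | monomer in chains / % | free monomer / % |
|---|---|---|---|
| Tuesday's | 1.50 | 69.5 | 24.9 |
| Tuesday's | 3.00 | 84.6 | 8.4 |
| Tuesday's | 6.00 | 91.1 | 0.1 |
| Tuesday's | 10.0 | 90.9 | 1.8 |
| Tuesday's | 20.0 | 91.8 | 0.1 |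
| Thursday's | 4.00 | 93.3 | 3.8 |
| Thursday's | 8.00 | 95.4 | 0.3 |
| Thursday's | 12.0 | 93.1 | 0 |
| Thursday's | 15.0 | 92.1 | 0 |
| Thursday's | 20.0 | 91.8 | 0 |

(standard deviation of a reading: 1 percentage point)

- the average divides the monomer in chains by the number of chains, living and dead together; two radicals that join make one chain
- on the list of suspects stand: initiator -> 2 initiating radical; free monomer + initiating radical -> growing radical + monomer in chains; free monomer + growing radical -> monomer in chains + growing radical; 2 growing radical -> dead chain; protic impurity + free monomer -> quenched substrate; monomer in chains -> over-reaction product
- the earlier runs do not show the number of chains; that part of a forecast is a guess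

1. which of the two ends with the longer chains by the average number of monomer units in a chain (living and dead chains, two that joined counted as one) ("neither" if they lie within 10%) (epsilon / zeta / neither)
2. average number of monomer units in a chain (living and dead chains, two that joined counted as one) at the end, epsilon
3. average number of monomer units in a chain (living and dead chains, two that joined counted as one) at the end, zeta

Early on, the protic impurity takes free monomer about one for one. Tuesday's first reading, at 1.50 h, misses 5.60% of the charge from both columns, and its last, at 20.0 h, misses 8.10%. In Tuesday's run the impurity's charge is 7.31% of the monomer's, so within the scatter these readings put the loss early and near that share.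

Chain growth carries the rest. Tuesday's readings of free monomer, taken as pseudo-first-order, give 0.876 h⁻¹ up to 1.50 h, counted from what the impurity leaves, and then 0.724 h⁻¹ up to 3.00 h. The second value reads as a half-life of 0.957 h, short against 20 h. The slowing, read through the scatter, points to a radical supply fading within hours, so this reckoning takes the initiator as decomposed by the end.

One initiator gives two radicals, and two radicals join into one chain. That makes one chain per initiator, which stays a guess, since the earlier runs show no chain numbers. The quantity to carry is then 90.0 in epsilon, the units per initiator: charged c(free monomer) less charged c(protic impurity), over charged c(initiator). Zeta gets 93.7, since the same impurity costs it 6.33% of its monomer against 10.0% in epsilon. The gap of 4.11% is under the margin, so this reckoning says neither.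

The forecast gives neither, with 115 for epsilon (55 to 220) and 115 for zeta (55 to 220), and it keeps the two together on the ground that the chain count “scales with charge”.

The flasks give neither, with 87.9 in epsilon and 92.2 in zeta.

    initiator → 2 initiating radical (k = 1.10 × 10⁻⁴ s⁻¹)
    free monomer + initiating radical → growing radical + monomer in chains (k = 2.10 × 10⁶ L mol⁻¹ s⁻¹)
    free monomer + growing radical → monomer in chains + growing radical, rate k3*[growing radical]*[free monomer] (k = 24000 L mol⁻¹ s⁻¹)
    2 growing radical → dead chain (k = 2.00 × 10⁸ L mol⁻¹ s⁻¹)
    protic impurity + free monomer → quenched substrate (k = 0.390 L mol⁻¹ s⁻¹)
    monomer in chains → over-reaction product (k = 2.00 × 10⁻⁷ s⁻¹)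

Both values sit just under the units per initiator, 90.0 and 93.7. The count holds on zeta in part because both its supplies shrink: at the end initiator stands at 0.036% of its charge and protic impurity at 0%. A zeta run with initiator kept up ends at 53.0, and one with impurity kept up at 54.9, against 92.2. For a neighbour of zeta with 0.76 mM of protic impurity, the units per initiator give 97.5, and that flask gives 95.9.

Readings and results are calculated on assumed constants; scatter was added.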